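**Strategy.** The 2,2-dimethylpyran ring of the chromene (O1, C2, C3, C4, C4a, C8a) is disconnected to a 2,2-dimethyl-2,3-dihydrobenzofuran whose benzylic carbon bears the future C4 as an exocyclic CH2OH. Triflation triggers a Wagner–Meerwein (neophyl) 1,2-shift that expands the five-membered ring and, after proton loss, installs C3=C4 in one operation. The step exploits that C4a lies between the oxygen-bearing carbons C5 and C8a, which makes it an excellent migrating terminus, and that quaternary C2 allows only the C3=C4 olefin; both furan epimers converge. The precursor comes from a Claisen rearrangement/hydroalkoxylation on O-2'; C3 of the isoflavan is set by Evans alkylation.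

Key step: step 17

Abbreviations: TIPS = triisopropylsilyl; MOM = methoxymethyl; Piv = pivaloyl; prenyl = 3-methylbut-2-en-1-yl; ArA = 2,4-dimethoxy-6-(methoxymethoxy)-3-prenylphenyl; "C5 chain" = (2E)-2-methyl-4-(pivaloyloxy)but-2-en-1-yl.

Assumption: 6-hydroxy-1-benzofuran-2(3H)-one (14, the lactone of 2,4-dihydroxyphenylacetic acid) is taken as a purchasable compound.

Remark: the Claisen shift in step 14 creates the furan C3 centre without control, so 25–29 are mixtures of two epimers at that carbon (isoflavan C3 is uniformly R); the key step removes this centre.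

**Step 1**
Reactants: 1 3,5-dimethoxyphenol
Product: 2 (3,5-dimethoxyphenoxy)triisopropylsilane
Conditions: TIPSCl, imidazole, DMF, rt
Reagents that add atoms: triisopropylsilyl chloride, CC(C)[Si](Cl)(C(C)C)C(C)C
Why: Imidazole-promoted phenol silylation should proceed cleanly, and the bulky, weakly coordinating OTIPS group leaves the next metalation to be directed by the two methoxy groups only.

**Step 2**
Reactants: 2 (3,5-dimethoxyphenoxy)triisopropylsilane
Product: 4 (3,5-dimethoxy-4-prenylphenoxy)triisopropylsilane, via aryllithium 3 (not isolated)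
Conditions: n-BuLi, THF, 0 °C → rt; then prenyl bromide, −78 °C → rt
Reagents that add atoms: n-butyllithium, [Li]CCCC (lithium of 3); prenyl bromide, CC(C)=CCBr
Why: Directed ortho-metalation should occur at the carbon flanked by both methoxy groups (cooperative direction, OTIPS shielded), and the aryllithium is then alkylated by prenyl bromide in an SN2 reaction.

**Step 3**
Reactants: 4 (3,5-dimethoxy-4-prenylphenoxy)triisopropylsilane
Product: 6 1,3-dimethoxy-5-(methoxymethoxy)-2-prenylbenzene, via phenol 5 (not isolated)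
Conditions: TBAF, THF, 0 °C; then i-Pr2NEt, MOMCl (excess), 0 °C → rt
Reagents that add atoms: chloromethyl methyl ether, COCCl
Why: Fluoride desilylation gives the tetrabutylammonium phenoxide, which is O-alkylated in the same flask (Williamson-type ether formation), exchanging the non-directing silyl group for the strongly ortho-directing MOM group.

**Step 4**
Reactants: 6 1,3-dimethoxy-5-(methoxymethoxy)-2-prenylbenzene
Product: 9 [2,4-dimethoxy-6-(methoxymethoxy)-3-prenylphenyl]methanol, via aryllithium 7 (not isolated), via aldehyde 8 (not isolated)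
Conditions: n-BuLi, THF, −20 → 0 °C; DMF, −78 → 0 °C; then MeOH, NaBH4, 0 °C
Reagents that add atoms: n-butyllithium, [Li]CCCC (lithium of 7); N,N-dimethylformamide, CN(C)C=O
Why: Directed ortho-metalation between OMOM and OMe (the two such sites are equivalent), formylation with DMF and in situ borohydride reduction should give the benzylic alcohol, with a short, cold metalation to avoid deprotonating the benzylic–allylic prenyl CH2.

**Step 5**
Reactants: 9 [2,4-dimethoxy-6-(methoxymethoxy)-3-prenylphenyl]methanol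
Product: 10 2,4-dimethoxy-6-(methoxymethoxy)-3-prenylbenzyl bromide
Conditions: CBr4, PPh3, 2,6-lutidine, CH2Cl2, −20 °C; filtered cold and used at once
Reagents that add atoms: carbon tetrabromide, BrC(Br)(Br)Br
Why: Appel bromination under neutral, buffered conditions should spare MOM and prenyl, and the highly ionisable trialkoxybenzyl bromide is used without purification.

**Step 6**
Reactants: 11 3-methylbut-2-en-1-ol
Product: 12 3-methylbut-2-en-1-yl pivalate
Conditions: PivCl, pyridine, DMAP (cat.), CH2Cl2, 0 °C → rt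
Reagents that add atoms: pivaloyl chloride, CC(C)(C)C(Cl)=O
Why: Standard acylation; the pivalate has no α-hydrogen and should resist enolate base, borohydride, mild acid and heat in the later steps.

**Step 7**
Reactants: 12 3-methylbut-2-en-1-yl pivalate
Product: 13 (2E)-4-hydroxy-3-methylbut-2-en-1-yl pivalate
Conditions: SeO2 (cat.), t-BuOOH, salicylic acid (cat.), CH2Cl2, rt
Reagents that add atoms: selenium dioxide, O=[Se]=O (oxygen carrier); tert-butyl hydroperoxide, CC(C)(C)OO (terminal oxidant)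
Why: Riley allylic oxidation (ene reaction, then [2,3]-shift) should hydroxylate the (E)-methyl group of the trisubstituted olefin selectively and give the (E)-allylic alcohol.

**Step 8**
Reactants: 14 6-hydroxy-1-benzofuran-2(3H)-one
Product: 15 6-(triisopropylsilyloxy)-1-benzofuran-2(3H)-one
Conditions: TIPSCl, imidazole, DMF, rt
Reagents that add atoms: triisopropylsilyl chloride, CC(C)[Si](Cl)(C(C)C)C(C)C
Why: Silylation of the only free hydroxyl; the lactone masks the 2-OH and the carboxyl group, so the two B-ring oxygens are differentiated without a selectivity problem.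

**Step 9**
Reactants: 15 6-(triisopropylsilyloxy)-1-benzofuran-2(3H)-one; 13 (2E)-4-hydroxy-3-methylbut-2-en-1-yl pivalate
Product: 17 methyl [2-(C5-chain-oxy)-4-(triisopropylsilyloxy)phenyl]acetate, via phenol ester 16 (not isolated)
Conditions: NaOMe (cat.), MeOH, 0 °C; AcOH (cat.), evaporate; then 13, PPh3, DIAD, THF, 0 °C → rt
Reagents that add atoms: methanol, CO
Why: Methoxide-catalysed transesterification opens the aryl lactone and frees only the 2-OH, which is then etherified with the primary allylic alcohol 13 in a Mitsunobu reaction (SN2 at CH2, olefin untouched).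

**Step 10**
Reactants: 17 methyl [2-(C5-chain-oxy)-4-(triisopropylsilyloxy)phenyl]acetate
Product: 18 [2-(C5-chain-oxy)-4-(triisopropylsilyloxy)phenyl]acetic acid
Conditions: Me3SnOH, 1,2-dichloroethane, 80 °C; then 1 M HCl wash
Reagents that add atoms: trimethyltin hydroxide, C[Sn](C)(C)O
Why: Trimethyltin hydroxide-mediated ester hydrolysis should cleave the unhindered methyl ester under neutral conditions while the pivalate and the aryl silyl ether survive.

**Step 11**
Reactants: 18 [2-(C5-chain-oxy)-4-(triisopropylsilyloxy)phenyl]acetic acid; 19 (4R)-4-benzyl-1,3-oxazolidin-2-one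
Product: 21 (4R)-4-benzyl-3-{[2-(C5-chain-oxy)-4-(triisopropylsilyloxy)phenyl]acetyl}-1,3-oxazolidin-2-one, via mixed anhydride 20 (not isolated)
Conditions: PivCl, Et3N, THF, −20 °C; then 19, LiCl, −20 °C → rt
Reagents that add atoms: pivaloyl chloride, CC(C)(C)C(Cl)=O (pivaloyl group of 20)
Why: N-acylation of the oxazolidinone through the mixed pivalic anhydride (LiCl/Et3N variant) attaches the auxiliary, with attack at the less hindered arylacetyl carbonyl.

**Step 12**
Reactants: 21 (4R)-4-benzyl-3-{[2-(C5-chain-oxy)-4-(triisopropylsilyloxy)phenyl]acetyl}-1,3-oxazolidin-2-one; 10 2,4-dimethoxy-6-(methoxymethoxy)-3-prenylbenzyl bromide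
Product: 23 (4R)-4-benzyl-3-{(2R)-3-ArA-2-[2-(C5-chain-oxy)-4-(triisopropylsilyloxy)phenyl]propanoyl}-1,3-oxazolidin-2-one, via sodium enolate 22 (not isolated)
Conditions: NaHMDS, THF, −78 °C; then 10, −78 → −45 °C; AcOH quench at −78 °C
Reagents that add atoms: sodium hexamethyldisilazide, C[Si](C)(C)N([Na])[Si](C)(C)C (sodium of 22)
Why: Evans asymmetric alkylation, in which the chelated (Z)-sodium enolate is benzylated on the face opposite the benzyl group of the (4R)-auxiliary, sets the new α-centre as R (the future isoflavan C3).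

**Step 13**
Reactants: 23 (4R)-4-benzyl-3-{(2R)-3-ArA-2-[2-(C5-chain-oxy)-4-(triisopropylsilyloxy)phenyl]propanoyl}-1,3-oxazolidin-2-one
Product: 24 (2R)-3-ArA-2-[2-(C5-chain-oxy)-4-(triisopropylsilyloxy)phenyl]propan-1-ol
Conditions: LiBH4, MeOH (1 equiv), THF, 0 °C
Reagents that add atoms: none
Why: Reductive cleavage of the N-acyloxazolidinone by lithium borohydride should give the primary alcohol without epimerisation and release 19 for recovery, while the hindered pivalate reacts much more slowly.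

**Step 14**
Reactants: 24 (2R)-3-ArA-2-[2-(C5-chain-oxy)-4-(triisopropylsilyloxy)phenyl]propan-1-ol
Product: 26 (2R)-2-[2,2-dimethyl-3-(pivaloyloxymethyl)-4-(triisopropylsilyloxy)-2,3-dihydro-1-benzofuran-7-yl]-3-(6-hydroxy-2,4-dimethoxy-3-prenylphenyl)propan-1-ol, via Claisen phenol 25 (not isolated)
Conditions: PhNEt2, 190 °C; dilute acid wash; then Amberlyst-15, CH2Cl2/MeOH (10:1), 40 °C
Reagents that add atoms: none
Why: The aromatic Claisen rearrangement ([3,3]) can deliver the allyl unit only to C3' (the other ortho position is substituted) and inverts it to a 1-(pivaloyloxymethyl)-2-methylallyl group, whose isopropenyl olefin then undergoes acid-catalysed Markovnikov hydroalkoxylation by the new 2'-OH (5-exo-trig, tertiary cation) to the 2,2-dimethyldihydrofuran while acidic methanol removes the MOM group; the new furan C3 centre is not controlled and need not be.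

**Step 15**
Reactants: 26 (2R)-2-[2,2-dimethyl-3-(pivaloyloxymethyl)-4-(triisopropylsilyloxy)-2,3-dihydro-1-benzofuran-7-yl]-3-(6-hydroxy-2,4-dimethoxy-3-prenylphenyl)propan-1-ol
Product: 27 {7-[(3R)-5,7-dimethoxy-6-prenyl-3,4-dihydro-2H-chromen-3-yl]-2,2-dimethyl-4-(triisopropylsilyloxy)-2,3-dihydro-1-benzofuran-3-yl}methyl pivalate
Conditions: PPh3, DIAD, THF, 0 °C → rt (dilute)
Reagents that add atoms: none
Why: Intramolecular Mitsunobu etherification (6-exo-tet) of the only free phenol with the primary alcohol closes the chroman ring at CH2, so the C3 stereocentre is not touched.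

**Step 16**
Reactants: 27 {7-[(3R)-5,7-dimethoxy-6-prenyl-3,4-dihydro-2H-chromen-3-yl]-2,2-dimethyl-4-(triisopropylsilyloxy)-2,3-dihydro-1-benzofuran-3-yl}methyl pivalate
Product: 28 {7-[(3R)-5,7-dimethoxy-6-prenyl-3,4-dihydro-2H-chromen-3-yl]-2,2-dimethyl-4-(triisopropylsilyloxy)-2,3-dihydro-1-benzofuran-3-yl}methanol
Conditions: DIBAL-H, CH2Cl2, −78 °C; Rochelle salt work-up
Reagents that add atoms: none
Why: Reductive ester cleavage by DIBAL-H frees the primary alcohol, while the aryl silyl ether, the aryl ethers and the olefins are inert.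

**Step 17**
Reactants: 28 {7-[(3R)-5,7-dimethoxy-6-prenyl-3,4-dihydro-2H-chromen-3-yl]-2,2-dimethyl-4-(triisopropylsilyloxy)-2,3-dihydro-1-benzofuran-3-yl}methanol
Product: 30 ({8-[(3R)-5,7-dimethoxy-6-prenyl-3,4-dihydro-2H-chromen-3-yl]-2,2-dimethyl-2H-chromen-5-yl}oxy)triisopropylsilane, via primary triflate 29 (not isolated)
Conditions: Tf2O, 2,6-di-tert-butyl-4-methylpyridine, CH2Cl2, −78 → 0 °C
Reagents that add atoms: triflic anhydride, O=S(=O)(OS(=O)(=O)C(F)(F)F)C(F)(F)F (triflyl group of 29)
Why: O-Triflation gives 29, whose ionisation is assisted by the electron-rich arene: the furan ipso carbon C3a, flanked by O1-bearing C7a and OTIPS-bearing C4, bridges to the CH2 (3-exo-tet closure of a phenonium ion) and the old C3–C3a bond then breaks, so the CH2 enters the ring as chromene C4, after which a 1,2-H shift to the doubly oxygen-stabilised benzylic C4 cation and loss of the C3 proton to the pyridine base should deliver the C3=C4 olefin. Migration of C2 instead of the aryl carbon would give the same benzylic cation directly and hence the same chromene, so the step is constitutionally convergent. The closest known reaction type is the dehydrative Wagner–Meerwein (neophyl) ring expansion of benzo-fused carbinols, such as 9-fluorenylmethanol to phenanthrene or xanthen-9-ylmethanol to dibenz[b,f]oxepine, together with the aryl-assisted solvolysis of β-arylethyl sulfonates. The six-membered ring arises from the five-membered one by this 1,2-carbon shift (expansion by one atom), not by a new cyclisation. No stereocentre is created: the uncontrolled furan C3 centre is destroyed, so both epimers of 28 funnel into one product, and the remote isoflavan C3 is untouched. The selectivity needed is carbon migration over hydride migration and over E2 loss of triflic acid to the exocyclic 3-methylene furan; it is secured by the two oxygen donors ortho to the migrating carbon, the hindered non-nucleophilic base and low temperature, while quaternary C2 (no hydrogen) guarantees that C3=C4 is the only ring olefin that can form.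

**Step 18**
Reactants: 30 ({8-[(3R)-5,7-dimethoxy-6-prenyl-3,4-dihydro-2H-chromen-3-yl]-2,2-dimethyl-2H-chromen-5-yl}oxy)triisopropylsilane
Product: 31 Kanzonol I
Conditions: TBAF, AcOH, THF, 0 °C
Reagents that add atoms: none
Why: Fluoride-mediated cleavage of the aryl silyl ether, buffered with acetic acid, should liberate the chromene 5-OH without affecting the chromene, the prenyl group or the stereocentre.

**Compound list**

1 | 3,5-dimethoxyphenol | COc1cc(O)cc(OC)c1 | starting material
2 | (3,5-dimethoxyphenoxy)triisopropylsilane | COc1cc(OC)cc(O[Si](C(C)C)(C(C)C)C(C)C)c1 | intermediate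
3 | [2,6-dimethoxy-4-(triisopropylsilyloxy)phenyl]lithium | [Li]c1c(OC)cc(O[Si](C(C)C)(C(C)C)C(C)C)cc1OC | intermediate (not isolated)
4 | (3,5-dimethoxy-4-prenylphenoxy)triisopropylsilane | COc1cc(O[Si](C(C)C)(C(C)C)C(C)C)cc(OC)c1CC=C(C)C | intermediate
5 | 3,5-dimethoxy-4-prenylphenol (formed as its tetrabutylammonium phenoxide) | COc1cc(O)cc(OC)c1CC=C(C)C | intermediate (not isolated)
6 | 1,3-dimethoxy-5-(methoxymethoxy)-2-prenylbenzene | COCOc1cc(OC)c(CC=C(C)C)c(OC)c1 | intermediate
7 | [2,4-dimethoxy-6-(methoxymethoxy)-3-prenylphenyl]lithium | [Li]c1c(OCOC)cc(OC)c(CC=C(C)C)c1OC | intermediate (not isolated)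
8 | 2,4-dimethoxy-6-(methoxymethoxy)-3-prenylbenzaldehyde | O=Cc1c(OCOC)cc(OC)c(CC=C(C)C)c1OC | intermediate (not isolated)
9 | [2,4-dimethoxy-6-(methoxymethoxy)-3-prenylphenyl]methanol | OCc1c(OCOC)cc(OC)c(CC=C(C)C)c1OC | intermediate
10 | 2,4-dimethoxy-6-(methoxymethoxy)-3-prenylbenzyl bromide | BrCc1c(OCOC)cc(OC)c(CC=C(C)C)c1OC | intermediate
11 | 3-methylbut-2-en-1-ol | CC(C)=CCO | starting material
12 | 3-methylbut-2-en-1-yl pivalate | CC(C)=CCOC(=O)C(C)(C)C | intermediate
13 | (2E)-4-hydroxy-3-methylbut-2-en-1-yl pivalate | CC(C)(C)C(=O)OC/C=C(\C)CO | intermediate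
14 | 6-hydroxy-1-benzofuran-2(3H)-one | O=C1Cc2ccc(O)cc2O1 | starting material
15 | 6-(triisopropylsilyloxy)-1-benzofuran-2(3H)-one | O=C1Cc2ccc(O[Si](C(C)C)(C(C)C)C(C)C)cc2O1 | intermediate
16 | methyl [2-hydroxy-4-(triisopropylsilyloxy)phenyl]acetate | COC(=O)Cc1ccc(O[Si](C(C)C)(C(C)C)C(C)C)cc1O | intermediate (not isolated)
17 | methyl [2-{[(2E)-2-methyl-4-(pivaloyloxy)but-2-en-1-yl]oxy}-4-(triisopropylsilyloxy)phenyl]acetate | COC(=O)Cc1ccc(O[Si](C(C)C)(C(C)C)C(C)C)cc1OC/C(C)=C/COC(=O)C(C)(C)C | intermediate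
18 | [2-{[(2E)-2-methyl-4-(pivaloyloxy)but-2-en-1-yl]oxy}-4-(triisopropylsilyloxy)phenyl]acetic acid | OC(=O)Cc1ccc(O[Si](C(C)C)(C(C)C)C(C)C)cc1OC/C(C)=C/COC(=O)C(C)(C)C | intermediate
19 | (4R)-4-benzyl-1,3-oxazolidin-2-one | O=C1N[C@H](Cc2ccccc2)CO1 | starting material
20 | mixed pivalic anhydride of acid 18 | CC(C)(C)C(=O)OC(=O)Cc1ccc(O[Si](C(C)C)(C(C)C)C(C)C)cc1OC/C(C)=C/COC(=O)C(C)(C)C | intermediate (not isolated)
21 | (4R)-4-benzyl-3-{[2-(C5-chain-oxy)-4-(triisopropylsilyloxy)phenyl]acetyl}-1,3-oxazolidin-2-one | O=C(Cc1ccc(O[Si](C(C)C)(C(C)C)C(C)C)cc1OC/C(C)=C/COC(=O)C(C)(C)C)N1[C@H](Cc2ccccc2)COC1=O | intermediate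
22 | sodium (Z)-enolate of imide 21 | [Na+].[O-]/C(=C\c1ccc(O[Si](C(C)C)(C(C)C)C(C)C)cc1OC/C(C)=C/COC(=O)C(C)(C)C)N1[C@H](Cc2ccccc2)COC1=O | intermediate (not isolated)
23 | (4R)-4-benzyl-3-{(2R)-3-ArA-2-[2-(C5-chain-oxy)-4-(triisopropylsilyloxy)phenyl]propanoyl}-1,3-oxazolidin-2-one | O=C([C@@H](c1ccc(O[Si](C(C)C)(C(C)C)C(C)C)cc1OC/C(C)=C/COC(=O)C(C)(C)C)Cc1c(OCOC)cc(OC)c(CC=C(C)C)c1OC)N1[C@H](Cc2ccccc2)COC1=O | intermediate
24 | (2R)-3-ArA-2-[2-(C5-chain-oxy)-4-(triisopropylsilyloxy)phenyl]propan-1-ol | OC[C@@H](c1ccc(O[Si](C(C)C)(C(C)C)C(C)C)cc1OC/C(C)=C/COC(=O)C(C)(C)C)Cc1c(OCOC)cc(OC)c(CC=C(C)C)c1OC | intermediate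
25 | (2R)-3-ArA-2-{2-hydroxy-3-[3-methyl-1-(pivaloyloxy)but-3-en-2-yl]-4-(triisopropylsilyloxy)phenyl}propan-1-ol, both epimers at the new benzylic carbon | OC[C@@H](c1ccc(O[Si](C(C)C)(C(C)C)C(C)C)c(C(COC(=O)C(C)(C)C)C(C)=C)c1O)Cc1c(OCOC)cc(OC)c(CC=C(C)C)c1OC | intermediate (not isolated)
26 | (2R)-2-[2,2-dimethyl-3-(pivaloyloxymethyl)-4-(triisopropylsilyloxy)-2,3-dihydro-1-benzofuran-7-yl]-3-(6-hydroxy-2,4-dimethoxy-3-prenylphenyl)propan-1-ol, both furan C3 epimers | OC[C@@H](c1ccc(O[Si](C(C)C)(C(C)C)C(C)C)c2c1OC(C)(C)C2COC(=O)C(C)(C)C)Cc1c(O)cc(OC)c(CC=C(C)C)c1OC | intermediate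
27 | {7-[(3R)-5,7-dimethoxy-6-prenyl-3,4-dihydro-2H-chromen-3-yl]-2,2-dimethyl-4-(triisopropylsilyloxy)-2,3-dihydro-1-benzofuran-3-yl}methyl pivalate, both furan C3 epimers | COc1cc2c(c(OC)c1CC=C(C)C)C[C@H](c1ccc(O[Si](C(C)C)(C(C)C)C(C)C)c3c1OC(C)(C)C3COC(=O)C(C)(C)C)CO2 | intermediate
28 | {7-[(3R)-5,7-dimethoxy-6-prenyl-3,4-dihydro-2H-chromen-3-yl]-2,2-dimethyl-4-(triisopropylsilyloxy)-2,3-dihydro-1-benzofuran-3-yl}methanol, both furan C3 epimers | COc1cc2c(c(OC)c1CC=C(C)C)C[C@H](c1ccc(O[Si](C(C)C)(C(C)C)C(C)C)c3c1OC(C)(C)C3CO)CO2 | intermediate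
29 | trifluoromethanesulfonate of alcohol 28, both furan C3 epimers | COc1cc2c(c(OC)c1CC=C(C)C)C[C@H](c1ccc(O[Si](C(C)C)(C(C)C)C(C)C)c3c1OC(C)(C)C3COS(=O)(=O)C(F)(F)F)CO2 | intermediate (not isolated)
30 | ({8-[(3R)-5,7-dimethoxy-6-prenyl-3,4-dihydro-2H-chromen-3-yl]-2,2-dimethyl-2H-chromen-5-yl}oxy)triisopropylsilane | COc1cc2c(c(OC)c1CC=C(C)C)C[C@H](c1ccc(O[Si](C(C)C)(C(C)C)C(C)C)c3c1OC(C)(C)C=C3)CO2 | intermediate
31 | Kanzonol I, 8-[(3R)-5,7-dimethoxy-6-(3-methylbut-2-en-1-yl)-3,4-dihydro-2H-chromen-3-yl]-2,2-dimethyl-2H-chromen-5-ol | COc1cc2c(c(OC)c1CC=C(C)C)C[C@H](c1ccc(O)c3c1OC(C)(C)C=C3)CO2 | target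

**Count.** Total: 18 steps. Longest linear sequence: 12 steps (from 1 through steps 1–5 and 12–18; equally from 11 through steps 6, 7 and 9–18).

**Steps most likely to fail**

Step 17 (key step). After ionisation of the triflate the cation may be drained by a 1,2-hydride shift or by E2 loss of triflic acid, both of which lead to the exocyclic 3-methylene furan instead of carbon migration. The fallback builds the pyran ring by a propargyl ether rearrangement; it sets out from 24 and returns to the route at 30. The substituted allyl group on O-2' is removed with Pd(PPh3)4 and morpholine (two successive Tsuji–Trost allyl transfers) to give (2R)-3-ArA-2-[2-hydroxy-4-(triisopropylsilyloxy)phenyl]propan-1-ol F1. The phenol is alkylated with 3-chloro-3-methylbut-1-yne (K2CO3, KI, CuI cat., acetone) to the aryl 1,1-dimethylpropargyl ether F2. Heating in PhNEt2 at 180 °C (propargyl Claisen shift to C3', 1,5-H shift, 6π-oxa-electrocyclisation) should give the MOM-protected chromene alcohol F3. HCl in MeOH removes the MOM group to give the chromene phenol alcohol F4, and Mitsunobu ring closure as in step 15 gives 30.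

Step 14. Part of the [3,3] migration may pass through the substituted ortho carbon C1' and on to the para position, and the acid needed for ring closure and MOM cleavage may protonate the A-ring prenyl olefin. The fallback closes the furan ring by halocyclisation instead of acid catalysis; it sets out from 25 (isolated after the thermal stage) and returns at 26. Iodoetherification (I2, NaHCO3, MeCN, 0 °C, 5-exo) gives the 2-(iodomethyl)-2-methyldihydrobenzofuran F5. Radical deiodination (Bu3SnH, AIBN, toluene, 80 °C) gives the MOM-protected 2,2-dimethyldihydrobenzofuran F6. ZnBr2 and n-PrSH in CH2Cl2 remove the MOM group without protic acid and give 26.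

Step 12. The very electron-rich bromide 10 may ionise and self-condense before C-alkylation, and the α-aryl imide may partly epimerise under the basic conditions. The fallback replaces auxiliary alkylation by condensation and asymmetric hydrogenation; it sets out from 18 and aldehyde 8 (step 4 stopped before NaBH4) and returns at 24. Perkin condensation (Ac2O, Et3N, 110 °C) gives the (E)-2,3-diarylacrylic acid F7. Carboxyl-directed asymmetric hydrogenation with a chiral iridium spiro phosphine–oxazoline catalyst (enantiomer chosen for R; isolated trisubstituted olefins lack the directing group and should stay) gives the (R)-2,3-diarylpropanoic acid F8. Reduction through the mixed carbonic anhydride (i-BuOCOCl, N-methylmorpholine; then NaBH4, H2O) gives 24.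

**Further compounds**

F1 | step 17 | (2R)-3-ArA-2-[2-hydroxy-4-(triisopropylsilyloxy)phenyl]propan-1-ol | OC[C@@H](c1ccc(O[Si](C(C)C)(C(C)C)C(C)C)cc1O)Cc1c(OCOC)cc(OC)c(CC=C(C)C)c1OC
F2 | step 17 | (2R)-3-ArA-2-{2-[(2-methylbut-3-yn-2-yl)oxy]-4-(triisopropylsilyloxy)phenyl}propan-1-ol | OC[C@@H](c1ccc(O[Si](C(C)C)(C(C)C)C(C)C)cc1OC(C)(C)C#C)Cc1c(OCOC)cc(OC)c(CC=C(C)C)c1OC
F3 | step 17 | (2R)-3-ArA-2-[2,2-dimethyl-5-(triisopropylsilyloxy)-2H-chromen-8-yl]propan-1-ol | OC[C@@H](c1ccc(O[Si](C(C)C)(C(C)C)C(C)C)c2c1OC(C)(C)C=C2)Cc1c(OCOC)cc(OC)c(CC=C(C)C)c1OC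
F4 | step 17 | (2R)-2-[2,2-dimethyl-5-(triisopropylsilyloxy)-2H-chromen-8-yl]-3-(6-hydroxy-2,4-dimethoxy-3-prenylphenyl)propan-1-ol | OC[C@@H](c1ccc(O[Si](C(C)C)(C(C)C)C(C)C)c2c1OC(C)(C)C=C2)Cc1c(O)cc(OC)c(CC=C(C)C)c1OC
F5 | step 14 | (2R)-3-ArA-2-[2-(iodomethyl)-2-methyl-3-(pivaloyloxymethyl)-4-(triisopropylsilyloxy)-2,3-dihydro-1-benzofuran-7-yl]propan-1-ol | OC[C@@H](c1ccc(O[Si](C(C)C)(C(C)C)C(C)C)c2c1OC(C)(CI)C2COC(=O)C(C)(C)C)Cc1c(OCOC)cc(OC)c(CC=C(C)C)c1OC
F6 | step 14 | (2R)-3-ArA-2-[2,2-dimethyl-3-(pivaloyloxymethyl)-4-(triisopropylsilyloxy)-2,3-dihydro-1-benzofuran-7-yl]propan-1-ol | OC[C@@H](c1ccc(O[Si](C(C)C)(C(C)C)C(C)C)c2c1OC(C)(C)C2COC(=O)C(C)(C)C)Cc1c(OCOC)cc(OC)c(CC=C(C)C)c1OC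
F7 | step 12 | (2E)-3-ArA-2-[2-(C5-chain-oxy)-4-(triisopropylsilyloxy)phenyl]prop-2-enoic acid | OC(=O)/C(=C/c1c(OCOC)cc(OC)c(CC=C(C)C)c1OC)c1ccc(O[Si](C(C)C)(C(C)C)C(C)C)cc1OC/C(C)=C/COC(=O)C(C)(C)C
F8 | step 12 | (2R)-3-ArA-2-[2-(C5-chain-oxy)-4-(triisopropylsilyloxy)phenyl]propanoic acid | OC(=O)[C@@H](c1ccc(O[Si](C(C)C)(C(C)C)C(C)C)cc1OC/C(C)=C/COC(=O)C(C)(C)C)Cc1c(OCOC)cc(OC)c(CC=C(C)C)c1OC
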